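**Plan**

- Azulene numbering is used for the bicycle (C3 isopropyl, C3a hydroxyl, C6 methyl, C8 ester oxygen, C8a angular methyl). Retrosynthetic cuts, in order: the ester C–O bond; ring bond C8–C8a; side-chain bond C5–C6; C3a–C4; the five-ring alkene C1=C8a (metathesis); C3a–C8a; C2–C3.
- Forward: an Evans aldol (C2–C3), a Weinreb ketone synthesis (C3a–C8a) and ring-closing metathesis give a 4-hydroxycyclopentenone. Vinyl addition (C3a–C4) and a B-alkyl Suzuki coupling (C5–C6) attach the Z-enal chain. A reductive allyl–aldehyde coupling then closes the seven-membered ring at C8–C8a; hydrogenation, redox adjustment at C8 and acylation finish the route.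
- Enabling feature: the quaternary C8a is the end of the three-carbon unit C2–C1–C8a inside the five-membered ring and is flanked by carbinol C3a, which carries the C4–C7 tether. As the γ-terminus of a cyclopent-2-enyl metal spanning C2–C1–C8a it can be joined to the C8 aldehyde carbon: two electrophilic carbons united after polarity reversal of the allylic chloride by CrCl2. The tether can deliver C8 only to the face of C8a cis to C4.
- Stereochemistry: C3 from the oxazolidinone auxiliary (aldol); C3a by vinyl addition anti to the isopropyl group; C8a by the tether-enforced cis ring fusion of the key step; C8 by catalyst-controlled (CBS) reduction of the C8 enone.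

Key step: step 10

**Route**

Step 1
Reactants: 1 (4S)-4-benzyl-3-(3-methylbutanoyl)-1,3-oxazolidin-2-one; 2 acrolein
Product: 4 (4S)-4-benzyl-3-[(2S,3R)-3-hydroxy-2-(propan-2-yl)pent-4-enoyl]-1,3-oxazolidin-2-one, via Z-dibutylboron enolate 3 (not isolated)
Conditions: Bu2BOTf, iPr2NEt, CH2Cl2, −78 °C; 2, −78 to 0 °C; pH 7 buffer, MeOH, H2O2
Reagents that add atoms: none
Why: Evans syn-aldol reaction: the Z-boron enolate should add to acrolein through a closed chair transition state on the face away from the benzyl group, setting the (2S) isopropyl-bearing carbon (later C3) and the (3R) carbinol (a handle that is lost in step 10).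

Step 2
Reactants: 4 (4S)-4-benzyl-3-[(2S,3R)-3-hydroxy-2-(propan-2-yl)pent-4-enoyl]-1,3-oxazolidin-2-one
Product: 5 (2S,3R)-3-hydroxy-N-methoxy-N-methyl-2-(propan-2-yl)pent-4-enamide
Conditions: MeNHOMe·HCl, AlMe3, CH2Cl2/THF, −20 °C to rt; aq. HCl work-up
Reagents that add atoms: N,O-dimethylhydroxylamine hydrochloride, CNOC.Cl
Why: Aluminium-amide transamination of a β-hydroxy imide (Weinreb amide formation) is directed by the aluminium alkoxide to the exocyclic carbonyl and should release the auxiliary without epimerisation.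

Step 3
Reactants: 5 (2S,3R)-3-hydroxy-N-methoxy-N-methyl-2-(propan-2-yl)pent-4-enamide; 6 isopropenylmagnesium bromide
Product: 7 (4S,5R)-5-hydroxy-2-methyl-4-(propan-2-yl)hepta-1,6-dien-3-one
Conditions: 6 (3.5 equiv), THF, −20 to 0 °C; aq. NH4Cl
Reagents that add atoms: none
Why: Weinreb ketone synthesis: after deprotonation of the hydroxyl the chelated tetrahedral adduct persists until work-up, so a single alkenyl group should be delivered.

Step 4
Reactants: 7 (4S,5R)-5-hydroxy-2-methyl-4-(propan-2-yl)hepta-1,6-dien-3-one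
Product: 8 (4R,5S)-4-hydroxy-2-methyl-5-(propan-2-yl)cyclopent-2-en-1-one
Conditions: second-generation Grubbs catalyst (5 mol %), CH2Cl2 (0.01 M), 40 °C
Reagents that add atoms: none
Why: Ring-closing metathesis between the monosubstituted alkene and the 1,1-disubstituted enone alkene should close the five-membered ring with loss of ethene; no stereocentre is touched and hydroxyl and isopropyl stay trans.

Step 5
Reactants: 8 (4R,5S)-4-hydroxy-2-methyl-5-(propan-2-yl)cyclopent-2-en-1-one; 9 vinylmagnesium bromide
Product: 10 (1S,4R,5S)-1-ethenyl-2-methyl-5-(propan-2-yl)cyclopent-2-ene-1,4-diol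
Conditions: 9 (3 equiv), CeCl3 (3 equiv), THF, −78 °C; aq. NH4Cl
Reagents that add atoms: none
Why: 1,2-Addition of the organocerium reagent (little enolisation or conjugate addition) should occur anti to the adjacent isopropyl group, so the new tertiary hydroxyl (future C3a) stands cis to isopropyl.

Step 6
Reactants: 11 but-2-yn-1-ol
Product: 13 (2Z)-3-iodobut-2-en-1-ol, via cyclic alkenylalanate 12 (not isolated)
Conditions: NaAlH2(OCH2CH2OMe)2, Et2O, 0 °C to rt; I2, THF, −78 °C
Reagents that add atoms: iodine, II
Why: Hydroxyl-directed trans-hydroalumination of a propargylic alcohol places aluminium on C3 cis to the CH2O group, and iodinolysis with retention fixes the Z geometry.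

Step 7
Reactants: 10 (1S,4R,5S)-1-ethenyl-2-methyl-5-(propan-2-yl)cyclopent-2-ene-1,4-diol; 13 (2Z)-3-iodobut-2-en-1-ol
Product: 15 (1S,4R,5S)-1-[(3Z)-5-hydroxy-3-methylpent-3-en-1-yl]-2-methyl-5-(propan-2-yl)cyclopent-2-ene-1,4-diol, via B-alkyl-9-borabicyclononane 14 (not isolated)
Conditions: 9-BBN-H (3 equiv), THF, 0 °C to rt; then 13, PdCl2(dppf) (5 mol %), aq. K3PO4, DMF, rt
Reagents that add atoms: none
Why: 9-BBN-H should hydroborate only the monosubstituted vinyl group at its terminus, and the B-alkyl Suzuki–Miyaura coupling joins C5 to C6 with retention of the Z alkene geometry.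

Step 8
Reactants: 15 (1S,4R,5S)-1-[(3Z)-5-hydroxy-3-methylpent-3-en-1-yl]-2-methyl-5-(propan-2-yl)cyclopent-2-ene-1,4-diol
Product: 16 (2Z)-5-[(1S,4R,5S)-1,4-dihydroxy-2-methyl-5-(propan-2-yl)cyclopent-2-en-1-yl]-3-methylpent-2-enal
Conditions: TEMPO (10 mol %), PhI(OAc)2 (1.1 equiv), CH2Cl2, 0 °C to rt
Reagents that add atoms: none
Why: Oxoammonium (TEMPO) oxidation is much faster at the unhindered primary allylic alcohol than at the hindered secondary one and is mild enough to keep the Z-enal geometry.

Step 9
Reactants: 16 (2Z)-5-[(1S,4R,5S)-1,4-dihydroxy-2-methyl-5-(propan-2-yl)cyclopent-2-en-1-yl]-3-methylpent-2-enal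
Product: 18 (2Z)-5-[(1S,4S,5R)-4-chloro-1-hydroxy-2-methyl-5-(propan-2-yl)cyclopent-2-en-1-yl]-3-methylpent-2-enal, via allylic mesylate 17 (not isolated)
Conditions: MsCl, 2,4,6-collidine, LiCl, DMF, 0 °C; used crude
Reagents that add atoms: lithium chloride, [Li+].[Cl-]
Why: Mesylation followed by chloride displacement is selective for the secondary allylic hydroxyl (the tertiary one is inert); any epimeric or allyl-transposed chloride converges on the same allylmetal in step 10.

Step 10
Reactants: 18 (2Z)-5-[(1S,4S,5R)-4-chloro-1-hydroxy-2-methyl-5-(propan-2-yl)cyclopent-2-en-1-yl]-3-methylpent-2-enal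
Product: 20 (3S,3aS,8R,8aR)-6,8a-dimethyl-3-(propan-2-yl)-3,3a,4,5,8,8a-hexahydroazulene-3a,8-diol, via allylchromium dichloride 19 (not isolated)
Conditions: CrCl2 (8 equiv), LiI (20 mol %), THF, rt, slow addition of 18 (final 0.003 M); aq. NH4Cl
Reagents that add atoms: none
Why: Two equivalents of divalent chromium reduce the allylic chloride to the trivalent allylchromium species 19, which adds through its γ-carbon (C8a) to the tethered aldehyde carbon C8 in a six-membered chair transition state; this is an intramolecular Nozaki–Hiyama allylation, a reductive union of two electrophilic carbons after polarity reversal of the allyl unit. The seven-membered ring closes by 7-exo-trig addition to the C=O group with transposition of the five-ring alkene to C1=C2; attack through C2 would need a bridged eight-membered ring and is not expected. The new quaternary centre C8a is controlled by C3a: the tether can reach only the face of the allyl unit on which it stands, so C8 is bonded cis to C4 and the methyl group ends up cis to the C3a hydroxyl (cis ring fusion). At C8 the chair model (methyl fixed E on the γ-carbon by the ring, aldehyde substituent equatorial) predicts the hydroxyl anti to the methyl group (8R); this centre is reset in steps 12 and 13, so either epimer can be carried on. The step needs 1,2- over 1,4-addition to the enal and cyclisation over dimerisation or protonation of 19: the closed transition state of allylchromium reagents gives 1,2-addition, the Z alkene and the fully substituted C3a fold the chain, and slow addition keeps the concentration low.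

Step 11
Reactants: 20 (3S,3aS,8R,8aR)-6,8a-dimethyl-3-(propan-2-yl)-3,3a,4,5,8,8a-hexahydroazulene-3a,8-diol
Product: 21 (3R,3aS,8R,8aR)-6,8a-dimethyl-3-(propan-2-yl)-1,2,3,3a,4,5,8,8a-octahydroazulene-3a,8-diol
Conditions: H2 (1 atm), RhCl(PPh3)3 (10 mol %), benzene, rt
Reagents that add atoms: none
Why: Homogeneous hydrogenation with RhCl(PPh3)3 should reduce the cis-disubstituted cyclopentene and leave the trisubstituted C6=C7 alkene; no stereocentre is formed.

Step 12
Reactants: 21 (3R,3aS,8R,8aR)-6,8a-dimethyl-3-(propan-2-yl)-1,2,3,3a,4,5,8,8a-octahydroazulene-3a,8-diol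
Product: 22 (3R,3aS,8aS)-3a-hydroxy-6,8a-dimethyl-3-(propan-2-yl)-2,3,3a,4,5,8a-hexahydroazulen-8(1H)-one
Conditions: Dess–Martin periodinane, CH2Cl2, 0 °C to rt
Reagents that add atoms: none
Why: Dess–Martin oxidation of the secondary allylic alcohol gives the enone and erases the C8 centre; the tertiary alcohol cannot be oxidised.

Step 13
Reactants: 22 (3R,3aS,8aS)-3a-hydroxy-6,8a-dimethyl-3-(propan-2-yl)-2,3,3a,4,5,8a-hexahydroazulen-8(1H)-one
Product: 23 (3R,3aS,8S,8aR)-6,8a-dimethyl-3-(propan-2-yl)-1,2,3,3a,4,5,8,8a-octahydroazulene-3a,8-diol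
Conditions: (R)-2-methyl-CBS-oxazaborolidine (1 equiv), catecholborane (3 equiv), toluene, −78 °C; aq. NaOH work-up
Reagents that add atoms: none
Why: Corey–Bakshi–Shibata reduction: with quaternary C8a as the large and alkenyl C7 as the small substituent, the (R)-oxazaborolidine should deliver hydride 1,2 to the face that gives the (8S) alcohol (hydroxyl cis to the angular methyl) under catalyst control.

Step 14
Reactants: 23 (3R,3aS,8S,8aR)-6,8a-dimethyl-3-(propan-2-yl)-1,2,3,3a,4,5,8,8a-octahydroazulene-3a,8-diol; 24 4-methoxybenzoyl chloride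
Product: 25 (3R,3aS,8S,8aR)-3a-hydroxy-6,8a-dimethyl-3-(propan-2-yl)-1,2,3,3a,4,5,8,8a-octahydroazulen-8-yl 4-methoxybenzoate
Conditions: 24 (1.5 equiv), Et3N, DMAP (20 mol %), CH2Cl2, 0 °C to rt
Reagents that add atoms: none
Why: DMAP-catalysed acylation should take place only at the secondary allylic hydroxyl, the tertiary C3a hydroxyl being too hindered.

**Compound list**

1 | (4S)-4-benzyl-3-(3-methylbutanoyl)-1,3-oxazolidin-2-one | CC(C)CC(=O)N1[C@@H](Cc2ccccc2)COC1=O | starting material
2 | acrolein (prop-2-enal) | C=CC=O | starting material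
3 | Z-dibutylboron enolate of 1 (not isolated) | CC(C)/C=C(\OB(CCCC)CCCC)N1[C@@H](Cc2ccccc2)COC1=O | intermediate
4 | (4S)-4-benzyl-3-[(2S,3R)-3-hydroxy-2-(propan-2-yl)pent-4-enoyl]-1,3-oxazolidin-2-one | C=C[C@@H](O)[C@H](C(C)C)C(=O)N1[C@@H](Cc2ccccc2)COC1=O | intermediate
5 | (2S,3R)-3-hydroxy-N-methoxy-N-methyl-2-(propan-2-yl)pent-4-enamide | C=C[C@@H](O)[C@H](C(C)C)C(=O)N(C)OC | intermediate
6 | isopropenylmagnesium bromide | CC(=C)[Mg]Br | starting material
7 | (4S,5R)-5-hydroxy-2-methyl-4-(propan-2-yl)hepta-1,6-dien-3-one | C=C[C@@H](O)[C@H](C(C)C)C(=O)C(C)=C | intermediate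
8 | (4R,5S)-4-hydroxy-2-methyl-5-(propan-2-yl)cyclopent-2-en-1-one (hydroxyl and isopropyl trans) | O=C1C(C)=C[C@@H](O)[C@@H]1C(C)C | intermediate
9 | vinylmagnesium bromide | C=C[Mg]Br | starting material
10 | (1S,4R,5S)-1-ethenyl-2-methyl-5-(propan-2-yl)cyclopent-2-ene-1,4-diol (tertiary hydroxyl cis to isopropyl) | C=C[C@@]1(O)C(C)=C[C@@H](O)[C@@H]1C(C)C | intermediate
11 | but-2-yn-1-ol | CC#CCO | starting material
12 | sodium cyclic (Z)-alkenylalanate from 11, aluminium bound to oxygen and to C3 (not isolated) | [Na+].CC1=CCO[Al-]1(OCCOC)OCCOC | intermediate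
13 | (2Z)-3-iodobut-2-en-1-ol | C/C(I)=C/CO | intermediate
14 | B-{2-[(1S,4R,5S)-1,4-dihydroxy-2-methyl-5-(propan-2-yl)cyclopent-2-en-1-yl]ethyl}-9-borabicyclo[3.3.1]nonane (not isolated; hydroxyls drawn free) | C1CCC2CCCC1B2CC[C@@]1(O)C(C)=C[C@@H](O)[C@@H]1C(C)C | intermediate
15 | (1S,4R,5S)-1-[(3Z)-5-hydroxy-3-methylpent-3-en-1-yl]-2-methyl-5-(propan-2-yl)cyclopent-2-ene-1,4-diol | OC/C=C(/C)CC[C@@]1(O)C(C)=C[C@@H](O)[C@@H]1C(C)C | intermediate
16 | (2Z)-5-[(1S,4R,5S)-1,4-dihydroxy-2-methyl-5-(propan-2-yl)cyclopent-2-en-1-yl]-3-methylpent-2-enal | O=C/C=C(/C)CC[C@@]1(O)C(C)=C[C@@H](O)[C@@H]1C(C)C | intermediate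
17 | 16 with the secondary ring hydroxyl as its methanesulfonate, configuration unchanged (not isolated) | O=C/C=C(/C)CC[C@@]1(O)C(C)=C[C@@H](OS(C)(=O)=O)[C@@H]1C(C)C | intermediate
18 | (2Z)-5-[(1S,4S,5R)-4-chloro-1-hydroxy-2-methyl-5-(propan-2-yl)cyclopent-2-en-1-yl]-3-methylpent-2-enal (configuration at the chloride carbon immaterial) | O=C/C=C(/C)CC[C@@]1(O)C(C)=C[C@H](Cl)[C@@H]1C(C)C | intermediate
19 | cyclopent-2-enylchromium dichloride derived from 18, trivalent chromium on the former chloride carbon (not isolated) | O=C/C=C(/C)CC[C@@]1(O)C(C)=CC([Cr](Cl)Cl)[C@@H]1C(C)C | intermediate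
20 | (3S,3aS,8R,8aR)-6,8a-dimethyl-3-(propan-2-yl)-3,3a,4,5,8,8a-hexahydroazulene-3a,8-diol (cis-fused; C8 hydroxyl trans to the C8a methyl) | O[C@@H]1C=C(C)CC[C@]2(O)[C@@H](C(C)C)C=C[C@]12C | intermediate
21 | (3R,3aS,8R,8aR)-6,8a-dimethyl-3-(propan-2-yl)-1,2,3,3a,4,5,8,8a-octahydroazulene-3a,8-diol | O[C@@H]1C=C(C)CC[C@]2(O)[C@@H](C(C)C)CC[C@]12C | intermediate
22 | (3R,3aS,8aS)-3a-hydroxy-6,8a-dimethyl-3-(propan-2-yl)-2,3,3a,4,5,8a-hexahydroazulen-8(1H)-one | O=C1C=C(C)CC[C@]2(O)[C@@H](C(C)C)CC[C@]12C | intermediate
23 | (3R,3aS,8S,8aR)-6,8a-dimethyl-3-(propan-2-yl)-1,2,3,3a,4,5,8,8a-octahydroazulene-3a,8-diol (C8 hydroxyl cis to the C8a methyl) | O[C@H]1C=C(C)CC[C@]2(O)[C@@H](C(C)C)CC[C@]12C | intermediate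
24 | 4-methoxybenzoyl chloride | COc1ccc(cc1)C(Cl)=O | starting material
25 | (3R,3aS,8S,8aR)-3a-hydroxy-6,8a-dimethyl-3-(propan-2-yl)-1,2,3,3a,4,5,8,8a-octahydroazulen-8-yl 4-methoxybenzoate | COc1ccc(C(=O)O[C@H]2C=C(C)CC[C@]3(O)[C@@H](C(C)C)CC[C@]23C)cc1 | target

**Step count and risks**

Total step count: 14. Longest linear sequence: 13 (steps 1–5 and 7–14); step 6 is a one-step branch.

Steps most likely to fail:

1. Step 10. The allylchromium intermediate may be protonated by the two free hydroxyls or couple intermolecularly instead of closing the seven-membered ring, and the labile cyclopentenyl chloride 18 may lose HCl before it is reduced. The fallback sets out from 16 and avoids the halide. Acetylation of the secondary allylic hydroxyl (Ac2O, pyridine, 0 °C) should give the allylic acetate F1. With Pd(PPh3)4 (zerovalent palladium, 5 mol %) and InI in THF at rt this is ionised to a π-allylpalladium complex and reduced in the flask to the trivalent allylindium species F2 (not isolated), which adds to the tethered aldehyde through its γ-carbon. The route is rejoined at 20.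

2. Step 13. Facial selectivity may be poor or reversed if the intrinsic bias of the cis-fused bicycle opposes the catalyst, or if the catalyst binds sluggishly next to the quaternary C8a. The fallback sets out from 22 and relies on substrate control instead. Et2BOMe in THF/MeOH at −78 °C ties the C3a hydroxyl and the C8 carbonyl into the diethylboron chelate F3 (not isolated), and external hydride from NaBH4 (Narasaka–Prasad reduction) should give the 1,3-syn diol. The route is rejoined at 23.

3. Step 8. The secondary allylic carbinol may be over-oxidised to a cyclopentenone, and the Z-enal may isomerise to E. The fallback sets out from 13 and moves the oxidation to the small fragment. MnO2 in CH2Cl2 should give (2Z)-3-iodobut-2-enal F4, which is coupled with borane 14 (made from 10 as in step 7) under the Suzuki conditions of step 7. The route is rejoined at 16.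

Further compounds
F1 | step 10 | (1R,4S,5S)-4-hydroxy-3-methyl-4-[(3Z)-3-methyl-5-oxopent-3-en-1-yl]-5-(propan-2-yl)cyclopent-2-en-1-yl acetate | O=C/C=C(/C)CC[C@@]1(O)C(C)=C[C@@H](OC(C)=O)[C@@H]1C(C)C
F2 | step 10 | cyclopent-2-enylindium acetate iodide derived from F1 (not isolated) | O=C/C=C(/C)CC[C@@]1(O)C(C)=CC([In](I)OC(C)=O)[C@@H]1C(C)C
F3 | step 13 | diethylboron chelate of 22, boron on the C3a oxygen (not isolated) | O=C1C=C(C)CC[C@]2(OB(CC)CC)[C@@H](C(C)C)CC[C@]12C
F4 | step 8 | (2Z)-3-iodobut-2-enal | C/C(I)=C/C=O
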